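The two benzenoid C–Br bonds are disconnected first, back to 1-methylindoline; the C2–Br and C3–Br bonds come last. In concentrated H2SO4 the indoline nitrogen is an ammonium centre, so within the benzene ring C4 and C6 lie meta to the N1-bearing C7a and ortho and para to the C3 methylene on C3a: both groups point to the same two carbons, sites that an indole or a free indoline does not offer. One operation with NBS should therefore install both bromines, while the saturated C2–C3 bond of the five-membered ring keeps pyrrole-type reactivity hidden. The precursor is commercial 1-methylindoline. DDQ then aromatises the five-membered ring and NBS brominates C3 and C2.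

Key step: step 1

Remark on the chemistry: 1-methylindoline is taken as a purchasable material. The ring is aromatised with a quinone before any NBS meets the free amine, because NBS would be expected to brominate C5 and C7 of an N-alkylaniline faster than it dehydrogenates it.

Step 1
Reactants: 1 1-methylindoline; 2 N-bromosuccinimide (2.2 equiv)
Product: 4 4,6-dibromo-1-methylindoline, via 6-bromo-1-methylindoline 3 (not isolated)
Conditions: NBS (2.2 equiv, in portions), conc. H2SO4, 0 °C to rt then 50 °C, dark; ice, aq NaOH to pH 10
Reagents that add atoms: N-bromosuccinimide, O=C1CCC(=O)N1Br
Why: Electrophilic aromatic bromination of a deactivated arene with NBS in concentrated H2SO4, in which protonated NBS delivers a bromonium equivalent to the fully N-protonated indoline and each substitution passes through a Wheland intermediate that loses a proton. The closest known reactions are the C6 bromination and nitration of indolinium ions in H2SO4 and the double bromination of 2-nitrotoluene at C4 and C6 in the same medium. No ring is closed and no stereocentre is formed. The step needs site selectivity for C4 and C6 over C5 and C7: the ammonium nitrogen on C7a directs meta and the C3 methylene on C3a directs ortho and para, and both point to C6 (the less hindered para site, expected first) and to C4. Once bromine sits on C6 its own ortho preference for C5 and C7 should be overruled, since these carbons are para and ortho to the ammonium group and meta to the alkyl arm, so the second bromine should enter at C4; either order of entry converges on 4. Dissolving 1 in a large excess of acid before NBS is added keeps the amine fully protonated, which is what shuts off attack at C5 and C7 and oxidation at nitrogen.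

Step 2
Reactants: 4 4,6-dibromo-1-methylindoline
Product: 5 4,6-dibromo-1-methylindole
Conditions: DDQ (1.1 equiv), toluene, rt to 60 °C; filtration, aq NaHCO3 wash
Reagents that add atoms: none
Why: Quinone dehydrogenation of an indoline to the indole, in which DDQ should take a hydride from C2, the carbon alpha to nitrogen, and the C3 proton is then lost, driven by the gain of the aromatic pyrrole ring; the aryl bromides are inert and no brominating agent is present while the substrate is still an electron-rich N-alkylaniline.

Step 3
Reactants: 5 4,6-dibromo-1-methylindole; 2 N-bromosuccinimide (2.1 equiv)
Product: 7 2,3,4,6-tetrabromo-1-methylindole, via 3,4,6-tribromo-1-methylindole 6 (not isolated)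
Conditions: NBS (2.1 equiv), THF, −78 °C to rt, dark; aq Na2S2O3
Reagents that add atoms: N-bromosuccinimide, O=C1CCC(=O)N1Br
Why: Electrophilic bromination of the indole, in which NBS should attack C3, the enamine carbon, to give 6, and the second equivalent then brominates C2, the only pyrrole CH left, as in the known 2,3-dibromination of 1-methylindoles with two equivalents of NBS; C5 and C7 of the benzene ring, each next to bromine and far less nucleophilic, should not compete at this stoichiometry.

Compound list (no compound in the route has a stereocentre)
1 | 1-methylindoline | CN1CCc2ccccc21 | starting material
2 | N-bromosuccinimide | O=C1CCC(=O)N1Br | starting material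
3 | 6-bromo-1-methylindoline (held in the acid as its N-protonated salt) | CN1CCc2ccc(Br)cc21 | intermediate
4 | 4,6-dibromo-1-methylindoline | CN1CCc2c(Br)cc(Br)cc21 | intermediate
5 | 4,6-dibromo-1-methylindole | Cn1ccc2c(Br)cc(Br)cc21 | intermediate
6 | 3,4,6-tribromo-1-methylindole | Cn1cc(Br)c2c(Br)cc(Br)cc21 | intermediate
7 | 2,3,4,6-tetrabromo-1-methylindole | Cn1c(Br)c(Br)c2c(Br)cc(Br)cc21 | target

Total step count: 3
Longest linear sequence: 3 steps

Steps most likely to fail

Step 1. The second bromination may lose site control or stall: the bromine already on C6 directs towards C5 and C7, and the doubly deactivated ammonium ion may stop at the monobromide 3. The fallback sets out from compound 1 and comes back at compound 4. The C6 substituent is introduced as a nitro group, which directs meta and so reinforces the ammonium group and the C3 methylene where bromine would oppose them. Nitration of 1 with KNO3 in concentrated H2SO4 at 0 °C, the known C6 nitration of indolinium ions, should give 1-methyl-6-nitroindoline F1. Dibromoisocyanuric acid in concentrated H2SO4, a stronger bromonium source than 2, should then brominate C4, the only position favoured by all three substituents, to give 4-bromo-1-methyl-6-nitroindoline F2. Iron powder and NH4Cl in aqueous ethanol should reduce the nitro group without touching the aryl bromide, giving 4-bromo-1-methylindolin-6-amine F3. Diazotisation with NaNO2 in aqueous HBr at 0 °C should form 4-bromo-1-methylindoline-6-diazonium bromide F4, and a Sandmeyer reaction with CuBr in HBr replaces the diazonium group by bromine to give 4.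

Step 3. The second bromination at C2 may fall behind, so that the electron-poor 3-bromoindole 6 is diverted into oxindole-type oxidation by traces of water or into bromination of the benzene ring. The fallback sets out from compound 5 and comes back at compound 7. The C2–Br bond is made through a C–B bond, not by electrophilic attack on the ring. Iridium-catalysed C–H borylation ([Ir(OMe)(cod)]2, 4,4'-di-tert-butyl-2,2'-bipyridine, B2pin2, THF, 60 °C) takes the C–H next to nitrogen in 1-alkylindoles and should leave the hindered C5–H and C7–H alone, giving 4,6-dibromo-1-methyl-2-(4,4,5,5-tetramethyl-1,3,2-dioxaborolan-2-yl)indole F5. CuBr2 in aqueous methanol at 80 °C should convert the boronate into the bromide, 2,4,6-tribromo-1-methylindole F6; any bromination at C3 in this step only anticipates the last one. One equivalent of 2 in THF then brominates the free C3 to give 7.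

Step 2. Over-oxidation may occur: the quinone may add to or couple at C3 of the newly formed indole, or oxidise the N-methyl group. The fallback sets out from compound 4 and comes back at compound 5. Hydride abstraction by a dissolved quinone is given up for a heterogeneous surface oxidation with an excess of activated manganese dioxide, MnO2, in refluxing toluene, a classical dehydrogenation of indolines. The indole is released into a solution that holds no soluble oxidant or electrophile, the oxidant is removed by filtration, and no new compound is made on the way (F0).

Further compounds
F1 | step 1 | 1-methyl-6-nitroindoline | CN1CCc2ccc([N+](=O)[O-])cc21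
F2 | step 1 | 4-bromo-1-methyl-6-nitroindoline | CN1CCc2c(Br)cc([N+](=O)[O-])cc21
F3 | step 1 | 4-bromo-1-methylindolin-6-amine | CN1CCc2c(Br)cc(N)cc21
F4 | step 1 | 4-bromo-1-methylindoline-6-diazonium bromide | CN1CCc2c(Br)cc([N+]#N)cc21.[Br-]
F5 | step 3 | 4,6-dibromo-1-methyl-2-(4,4,5,5-tetramethyl-1,3,2-dioxaborolan-2-yl)indole | Cn1c(B3OC(C)(C)C(C)(C)O3)cc2c(Br)cc(Br)cc21
F6 | step 3 | 2,4,6-tribromo-1-methylindole | Cn1c(Br)cc2c(Br)cc(Br)cc21
F0 | step 2 | none | none
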